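The plan rests on an intramolecular Diels–Alder disconnection of ring A (C1–C5, C10; labdane numbering): the C4 formyl group marks C4=C5 as the dienophile and the C3 acetate marks C3=C2–C1=C10 as a 1-acetoxydiene. In one operation the key step makes the C3–C4 and C5–C10 bonds, closing ring A by cycloaddition and ring B (C5–C10) as the tether ring, and sets C3, C4, C5 and C10 under the control of C9. Its precursor is an acyclic tetraene: an (E,E)-dienyl acetate linked through the C9 stereocentre and the (Z)-C7=C8 alkene to a (Z)-2-methyl enal, assembled from three small fragments.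

Key step: step 15

Remark: labdane numbering (C1–C20) is used for all skeletal atoms; the target is (3S,4S,5S,9R,10S,13E). Compounds 1, 2, 5 and 9 and all reagents are taken as commercial.

Step 1
Reactants: 1 tert-butyl but-2-ynoate; 2 but-3-en-1-ylmagnesium bromide
Product: 3 tert-butyl (2E)-3-methylhepta-2,6-dienoate
Conditions: 2, CuBr·SMe2 (1.05 equiv), THF, −40 °C; then 1, −78 °C; aq NH4Cl at −78 °C
Reagents that add atoms: none
Why: Syn-carbocupration of the ynoate (organocopper conjugate addition) at −78 °C puts the new chain cis to H and so should fix the (E)-3-methyl-2-enoate geometry of the side chain (C13=C14).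

Step 2
Reactants: 3 tert-butyl (2E)-3-methylhepta-2,6-dienoate
Product: 4 tert-butyl (2E,6E)-3-methyl-8-oxoocta-2,6-dienoate
Conditions: crotonaldehyde (5 equiv), second-generation Hoveyda–Grubbs catalyst (3 mol %), CH2Cl2, 40 °C
Reagents that add atoms: (2E)-but-2-enal (crotonaldehyde), C/C=C/C=O
Why: Olefin cross-metathesis of the terminal alkene with the electron-poor partner should give the (E)-enal, while the trisubstituted conjugated enoate is inert to the ruthenium carbene.

Step 3
Reactants: 5 but-2-yn-1-ol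
Product: 7 (2Z)-3-iodobut-2-en-1-ol, via cyclic alkenylalanate 6 (not isolated)
Conditions: NaAlH2(OCH2CH2OCH3)2, Et2O, 0 → 23 °C; then I2, THF, −78 °C
Reagents that add atoms: iodine, II
Why: trans-Hydroalumination of the propargylic alcohol through the oxygen-bound alanate, then iodinolysis with retention, should give the (Z)-vinyl iodide (iodine cis to CH2OH).

Step 4
Reactants: 7 (2Z)-3-iodobut-2-en-1-ol
Product: 8 (2Z)-1-bromo-3-iodobut-2-ene
Conditions: CBr4, PPh3, CH2Cl2, 0 °C
Reagents that add atoms: tetrabromomethane, BrC(Br)(Br)Br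
Why: The Appel reaction converts the primary allylic alcohol into the bromide under neutral conditions that leave the vinyl iodide geometry untouched.

Step 5
Reactants: 9 prop-2-yn-1-ol
Product: 11 (2Z)-3-iodo-2-methylprop-2-en-1-ol, via alkenylmagnesium alkoxide 10 (not isolated)
Conditions: MeMgBr (2.5 equiv), CuI (10 mol %), THF, −10 → 23 °C; then I2, −78 → 0 °C
Reagents that add atoms: methylmagnesium bromide, C[Mg]Br; iodine, II
Why: Copper-catalysed anti-carbomagnesiation of the propargylic alkoxide puts methyl on C2 and magnesium cis to CH2O, and iodinolysis with retention should give the (Z)-iodide.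

Step 6
Reactants: 11 (2Z)-3-iodo-2-methylprop-2-en-1-ol
Product: 12 tert-butyl{[(2Z)-3-iodo-2-methylprop-2-en-1-yl]oxy}dimethylsilane
Conditions: TBSCl, imidazole, CH2Cl2, 23 °C
Reagents that add atoms: tert-butyldimethylsilyl chloride, CC(C)(C)[Si](C)(C)Cl
Why: Standard silylation protects the allylic alcohol (the future C19) before metalation.

Step 7
Reactants: 12 tert-butyl{[(2Z)-3-iodo-2-methylprop-2-en-1-yl]oxy}dimethylsilane; 8 (2Z)-1-bromo-3-iodobut-2-ene
Product: 15 tert-butyl{[(2Z,5Z)-6-iodo-2-methylhepta-2,5-dien-1-yl]oxy}dimethylsilane, via alkenyllithium 13 (not isolated), via alkenylmagnesium bromide 14 (not isolated)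
Conditions: 12, t-BuLi (2 equiv), Et2O, −78 °C; MgBr2·OEt2; then 8, CuI (10 mol %), THF, −78 → −20 °C
Reagents that add atoms: none
Why: Iodine–lithium exchange with retention, transmetalation to magnesium and copper-catalysed SN2 coupling with the primary allylic bromide should join the two (Z)-alkenes into the skipped diene C4=C5–C6–C7=C8, the low temperature suppressing 1,4-silyl migration and the vinyl iodide of 8 staying intact.

Step 8
Reactants: 15 tert-butyl{[(2Z,5Z)-6-iodo-2-methylhepta-2,5-dien-1-yl]oxy}dimethylsilane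
Product: 17 tert-butyldimethyl{[(2Z,5E)-2-methyl-6-(4,4,5,5-tetramethyl-1,3,2-dioxaborolan-2-yl)hepta-2,5-dien-1-yl]oxy}silane, via alkenyllithium 16 (not isolated)
Conditions: t-BuLi (2 equiv), Et2O, −78 °C; then 2-isopropoxy-4,4,5,5-tetramethyl-1,3,2-dioxaborolane, −78 → 23 °C
Reagents that add atoms: 2-isopropoxy-4,4,5,5-tetramethyl-1,3,2-dioxaborolane, CC(C)OB1OC(C)(C)C(C)(C)O1
Why: Iodine–lithium exchange and borylation proceed with retention, so boron takes the place of iodine cis to C6 (the descriptor changes only because of the priority rules).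

Step 9
Reactants: 4 tert-butyl (2E,6E)-3-methyl-8-oxoocta-2,6-dienoate; 17 tert-butyldimethyl{[(2Z,5E)-2-methyl-6-(4,4,5,5-tetramethyl-1,3,2-dioxaborolan-2-yl)hepta-2,5-dien-1-yl]oxy}silane
Product: 18 tert-butyl (2E,6S)-6-[(2Z,5Z)-7-{[tert-butyl(dimethyl)silyl]oxy}-6-methylhepta-2,5-dien-2-yl]-3-methyl-8-oxooct-2-enoate
Conditions: [RhCl(C2H4)2]2 (2.5 mol %), (1R,4R)-2,5-diphenylbicyclo[2.2.2]octa-2,5-diene (5.5 mol %), KOH (0.5 equiv), dioxane/H2O 10:1, 30 °C
Reagents that add atoms: none
Why: The Hayashi–Miyaura rhodium-catalysed asymmetric 1,4-addition of an alkenylboronate to an enal should set C9 by delivery of the alkenyl group to the Si face of the enal β-carbon (the facial sense this ligand antipode shows in forming (R)-3-phenylcyclohexanone; the other antipode is used if a trial run shows the opposite sense), and the β,β-disubstituted enoate does not react.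

Step 10
Reactants: 18 tert-butyl (2E,6S)-6-[(2Z,5Z)-7-{[tert-butyl(dimethyl)silyl]oxy}-6-methylhepta-2,5-dien-2-yl]-3-methyl-8-oxooct-2-enoate
Product: 19 tert-butyl (2E,6R)-6-[(2Z,5Z)-7-{[tert-butyl(dimethyl)silyl]oxy}-6-methylhepta-2,5-dien-2-yl]-7-formyl-3-methylocta-2,7-dienoate
Conditions: aq CH2O (37 %), pyrrolidine (10 mol %), propionic acid (10 mol %), i-PrOH, 45 °C
Reagents that add atoms: formaldehyde, C=O
Why: Amine-catalysed Mannich condensation–elimination (organocatalytic α-methylenation of an aldehyde) installs the future C20 on C10 without strong base, C9 being β to the carbonyl and therefore safe.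

Step 11
Reactants: 19 tert-butyl (2E,6R)-6-[(2Z,5Z)-7-{[tert-butyl(dimethyl)silyl]oxy}-6-methylhepta-2,5-dien-2-yl]-7-formyl-3-methylocta-2,7-dienoate
Product: 20 tert-butyl (2E,6S,7RS)-6-[(2Z,5Z)-7-{[tert-butyl(dimethyl)silyl]oxy}-6-methylhepta-2,5-dien-2-yl]-3,7-dimethyl-8-oxooct-2-enoate
Conditions: [CuH(PPh3)]6 (0.3 equiv), toluene/THF, H2O (2 equiv), 23 °C
Reagents that add atoms: none
Why: Conjugate reduction of the 2-substituted acrolein by the copper hydride hexamer (Stryker reduction) should give the α-methyl aldehyde as a mixture of C10 epimers, a centre that is erased in step 13.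

Step 12
Reactants: 20 tert-butyl (2E,6S,7RS)-6-[(2Z,5Z)-7-{[tert-butyl(dimethyl)silyl]oxy}-6-methylhepta-2,5-dien-2-yl]-3,7-dimethyl-8-oxooct-2-enoate
Product: 21 tert-butyl (2E,6S,7RS,8E)-6-[(2Z,5Z)-7-{[tert-butyl(dimethyl)silyl]oxy}-6-methylhepta-2,5-dien-2-yl]-3,7-dimethyl-10-oxodeca-2,8-dienoate
Conditions: Ph3P=CHCHO (1.3 equiv), toluene, 90 °C
Reagents that add atoms: (triphenylphosphoranylidene)acetaldehyde, O=CC=P(c1ccccc1)(c1ccccc1)c1ccccc1
Why: Wittig olefination with the stabilised formylmethylene ylide adds C2 and C3 and should give the (E)-enal.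

Step 13
Reactants: 21 tert-butyl (2E,6S,7RS,8E)-6-[(2Z,5Z)-7-{[tert-butyl(dimethyl)silyl]oxy}-6-methylhepta-2,5-dien-2-yl]-3,7-dimethyl-10-oxodeca-2,8-dienoate
Product: 23 tert-butyl (2E,6R,7E,9E)-10-acetoxy-6-[(2Z,5Z)-7-{[tert-butyl(dimethyl)silyl]oxy}-6-methylhepta-2,5-dien-2-yl]-3,7-dimethyldeca-2,7,9-trienoate, via potassium dienolate 22 (not isolated)
Conditions: KN(SiMe3)2 (1.1 equiv), THF, −78 °C; then Ac2O, −78 → 0 °C
Reagents that add atoms: acetic anhydride, CC(=O)OC(C)=O
Why: Kinetic γ-deprotonation of the enal and O-acetylation of the dienolate, stereoconvergent for both C10 epimers, should give the (E,E)-dienyl acetate because the s-trans enal leads to the (E)-enol acetate and A(1,3) strain keeps the small methyl group, not the branched C9, syn to C2.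

Step 14
Reactants: 23 tert-butyl (2E,6R,7E,9E)-10-acetoxy-6-[(2Z,5Z)-7-{[tert-butyl(dimethyl)silyl]oxy}-6-methylhepta-2,5-dien-2-yl]-3,7-dimethyldeca-2,7,9-trienoate
Product: 24 tert-butyl (2E,6R,7E,9E)-10-acetoxy-6-[(2Z,5Z)-7-hydroxy-6-methylhepta-2,5-dien-2-yl]-3,7-dimethyldeca-2,7,9-trienoate
Conditions: HF·pyridine, pyridine, THF, 0 → 23 °C
Reagents that add atoms: none
Why: Buffered fluoride desilylation frees the primary allylic alcohol without touching the enol acetate or the tert-butyl ester.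

Step 15
Reactants: 24 tert-butyl (2E,6R,7E,9E)-10-acetoxy-6-[(2Z,5Z)-7-hydroxy-6-methylhepta-2,5-dien-2-yl]-3,7-dimethyldeca-2,7,9-trienoate
Product: 26 tert-butyl (2E)-5-[(1R,4aS,5S,6S,8aS)-6-acetoxy-5-formyl-2,5,8a-trimethyl-1,4,4a,5,6,8a-hexahydronaphthalen-1-yl]-3-methylpent-2-enoate, via (Z)-enal 25 (not isolated)
Conditions: MnO2 (20 equiv), toluene, 23 °C; filtration through Celite; then toluene (0.005 M), BHT (10 mol %), base-washed sealed tube, 130 °C
Reagents that add atoms: none
Why: After in-flask MnO2 oxidation to (Z)-enal 25, a concerted but asynchronous thermal [4+2] cycloaddition (diene HOMO, enal LUMO) joins C3 to C4 and C5 to C10; the closest known reaction type is the type 1 intramolecular Diels–Alder reaction of 1,7,9-decatrienals. Ring A (C1–C5, C10) closes as the six-membered cycloaddition ring and ring B (C5–C10) as the six-membered tether ring through the anti (trans-fusing) transition state, in which the C5–C10 bond between the enal β-carbon and the more nucleophilic diene terminus is the more advanced. C3 follows from the (E)-enol acetate (acetoxy outside, hence trans to the exo formyl group), C4 from the (Z)-enal (formyl cis to tether carbon C6, both exo, C4 methyl endo), and C5 and C10 from suprafacial addition with the C10 methyl inside, which gives the trans fusion with the angular methyl syn to the formyl group. All four centres are set relative to C9, because H-9 should lie in the diene plane next to H-1 (least A(1,3) strain), so that the C11 side chain points away from the incoming dienophile and ends up equatorial on ring B. The step needs anti over syn tether topology, this diene face and survival of the (Z)-enal geometry; the terminal activation of the dienophile, the pre-organising (Z)-C7=C8 alkene, the C9 substituent and neutral, radical-inhibited conditions without Lewis acid are expected to secure them.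

Step 16
Reactants: 26 tert-butyl (2E)-5-[(1R,4aS,5S,6S,8aS)-6-acetoxy-5-formyl-2,5,8a-trimethyl-1,4,4a,5,6,8a-hexahydronaphthalen-1-yl]-3-methylpent-2-enoate
Product: 27 tert-butyl (2E)-5-[(1R,4aS,5S,6S,8aS)-6-acetoxy-5-formyl-2,5,8a-trimethyl-1,4,4a,5,6,7,8,8a-octahydronaphthalen-1-yl]-3-methylpent-2-enoate
Conditions: KO2CN=NCO2K (10 equiv), AcOH (20 equiv), pyridine, 23 °C
Reagents that add atoms: none
Why: Diimide reduction should saturate only the cis-disubstituted C1=C2 bond, leaving the two trisubstituted alkenes, the aldehyde and the allylic acetate (which palladium-catalysed hydrogenation would cleave).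

Step 17
Reactants: 27 tert-butyl (2E)-5-[(1R,4aS,5S,6S,8aS)-6-acetoxy-5-formyl-2,5,8a-trimethyl-1,4,4a,5,6,7,8,8a-octahydronaphthalen-1-yl]-3-methylpent-2-enoate
Product: 29 (2E)-5-[(1R,4aS,5S,6S,8aS)-6-acetoxy-5-formyl-2,5,8a-trimethyl-1,4,4a,5,6,7,8,8a-octahydronaphthalen-1-yl]-3-methylpent-2-enoic acid, via trimethylsilyl ester 28 (not isolated)
Conditions: TMSOTf (3 equiv), 2,6-lutidine (4 equiv), CH2Cl2, 0 °C; then H2O
Reagents that add atoms: none
Why: Silyl triflate-mediated cleavage of the tert-butyl ester (loss of 2-methylpropene) and hydrolysis of the silyl ester on work-up should give the acid without protic acid that could move the C7=C8 bond; the acetate and the non-enolisable aldehyde are expected to survive.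

Compound list
1 | tert-butyl but-2-ynoate | CC#CC(=O)OC(C)(C)C | starting material
2 | but-3-en-1-ylmagnesium bromide | C=CCC[Mg]Br | starting material
3 | tert-butyl (2E)-3-methylhepta-2,6-dienoate | C=CCC/C(C)=C/C(=O)OC(C)(C)C | intermediate
4 | tert-butyl (2E,6E)-3-methyl-8-oxoocta-2,6-dienoate | O=C/C=C/CC/C(C)=C/C(=O)OC(C)(C)C | intermediate
5 | but-2-yn-1-ol | CC#CCO | starting material
6 | sodium 2,2-bis(2-methoxyethoxy)-3-methyl-2,5-dihydro-1,2-oxaaluminol-2-uide (cyclic alkenylalanate) | [Na+].CC1=CCO[Al-]1(OCCOC)OCCOC | intermediate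
7 | (2Z)-3-iodobut-2-en-1-ol | C/C(I)=C/CO | intermediate
8 | (2Z)-1-bromo-3-iodobut-2-ene | C/C(I)=C/CBr | intermediate
9 | prop-2-yn-1-ol | C#CCO | starting material
10 | bromomagnesium (2Z)-3-(bromomagnesio)-2-methylprop-2-en-1-olate | Br[Mg]/C=C(/C)CO[Mg]Br | intermediate
11 | (2Z)-3-iodo-2-methylprop-2-en-1-ol | I/C=C(/C)CO | intermediate
12 | tert-butyl{[(2Z)-3-iodo-2-methylprop-2-en-1-yl]oxy}dimethylsilane | I/C=C(/C)CO[Si](C)(C)C(C)(C)C | intermediate
13 | {(1Z)-3-[(tert-butyldimethylsilyl)oxy]-2-methylprop-1-en-1-yl}lithium | [Li]/C=C(/C)CO[Si](C)(C)C(C)(C)C | intermediate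
14 | {(1Z)-3-[(tert-butyldimethylsilyl)oxy]-2-methylprop-1-en-1-yl}magnesium bromide | Br[Mg]/C=C(/C)CO[Si](C)(C)C(C)(C)C | intermediate
15 | tert-butyl{[(2Z,5Z)-6-iodo-2-methylhepta-2,5-dien-1-yl]oxy}dimethylsilane | C/C(I)=C/C/C=C(/C)CO[Si](C)(C)C(C)(C)C | intermediate
16 | alkenyllithium from 15 (lithium in place of iodine, geometry retained) | C/C([Li])=C/C/C=C(/C)CO[Si](C)(C)C(C)(C)C | intermediate
17 | tert-butyldimethyl{[(2Z,5E)-2-methyl-6-(4,4,5,5-tetramethyl-1,3,2-dioxaborolan-2-yl)hepta-2,5-dien-1-yl]oxy}silane | C/C(B1OC(C)(C)C(C)(C)O1)=C/C/C=C(/C)CO[Si](C)(C)C(C)(C)C | intermediate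
18 | tert-butyl (2E,6S)-6-[(2Z,5Z)-7-{[tert-butyl(dimethyl)silyl]oxy}-6-methylhepta-2,5-dien-2-yl]-3-methyl-8-oxooct-2-enoate | O=CC[C@H](CC/C(C)=C/C(=O)OC(C)(C)C)/C(C)=C\C/C=C(C)\CO[Si](C)(C)C(C)(C)C | intermediate
19 | tert-butyl (2E,6R)-6-[(2Z,5Z)-7-{[tert-butyl(dimethyl)silyl]oxy}-6-methylhepta-2,5-dien-2-yl]-7-formyl-3-methylocta-2,7-dienoate | O=CC(=C)[C@H](CC/C(C)=C/C(=O)OC(C)(C)C)/C(C)=C\C/C=C(C)\CO[Si](C)(C)C(C)(C)C | intermediate
20 | tert-butyl (2E,6S,7RS)-6-[(2Z,5Z)-7-{[tert-butyl(dimethyl)silyl]oxy}-6-methylhepta-2,5-dien-2-yl]-3,7-dimethyl-8-oxooct-2-enoate | O=CC(C)[C@H](CC/C(C)=C/C(=O)OC(C)(C)C)/C(C)=C\C/C=C(C)\CO[Si](C)(C)C(C)(C)C | intermediate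
21 | tert-butyl (2E,6S,7RS,8E)-6-[(2Z,5Z)-7-{[tert-butyl(dimethyl)silyl]oxy}-6-methylhepta-2,5-dien-2-yl]-3,7-dimethyl-10-oxodeca-2,8-dienoate | O=C/C=C/C(C)[C@H](CC/C(C)=C/C(=O)OC(C)(C)C)/C(C)=C\C/C=C(C)\CO[Si](C)(C)C(C)(C)C | intermediate
22 | potassium (1E,3E)-dienolate of 21 | [K+].[O-]/C=C/C=C(C)/[C@H](CC/C(C)=C/C(=O)OC(C)(C)C)/C(C)=C\C/C=C(C)\CO[Si](C)(C)C(C)(C)C | intermediate
23 | tert-butyl (2E,6R,7E,9E)-10-acetoxy-6-[(2Z,5Z)-7-{[tert-butyl(dimethyl)silyl]oxy}-6-methylhepta-2,5-dien-2-yl]-3,7-dimethyldeca-2,7,9-trienoate | CC(=O)O/C=C/C=C(C)/[C@H](CC/C(C)=C/C(=O)OC(C)(C)C)/C(C)=C\C/C=C(C)\CO[Si](C)(C)C(C)(C)C | intermediate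
24 | tert-butyl (2E,6R,7E,9E)-10-acetoxy-6-[(2Z,5Z)-7-hydroxy-6-methylhepta-2,5-dien-2-yl]-3,7-dimethyldeca-2,7,9-trienoate | CC(=O)O/C=C/C=C(C)/[C@H](CC/C(C)=C/C(=O)OC(C)(C)C)/C(C)=C\C/C=C(C)\CO | intermediate
25 | tert-butyl (2E,6R,7E,9E)-10-acetoxy-3,7-dimethyl-6-[(2Z,5Z)-6-methyl-7-oxohepta-2,5-dien-2-yl]deca-2,7,9-trienoate | CC(=O)O/C=C/C=C(C)/[C@H](CC/C(C)=C/C(=O)OC(C)(C)C)/C(C)=C\C/C=C(C)\C=O | intermediate
26 | tert-butyl (2E)-5-[(1R,4aS,5S,6S,8aS)-6-acetoxy-5-formyl-2,5,8a-trimethyl-1,4,4a,5,6,8a-hexahydronaphthalen-1-yl]-3-methylpent-2-enoate | CC(=O)O[C@H]1C=C[C@@]2(C)[C@H](CC/C(C)=C/C(=O)OC(C)(C)C)C(C)=CC[C@@H]2[C@]1(C)C=O | intermediate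
27 | tert-butyl (2E)-5-[(1R,4aS,5S,6S,8aS)-6-acetoxy-5-formyl-2,5,8a-trimethyl-1,4,4a,5,6,7,8,8a-octahydronaphthalen-1-yl]-3-methylpent-2-enoate | CC(=O)O[C@H]1CC[C@@]2(C)[C@H](CC/C(C)=C/C(=O)OC(C)(C)C)C(C)=CC[C@@H]2[C@]1(C)C=O | intermediate
28 | trimethylsilyl ester of 29 | CC(=O)O[C@H]1CC[C@@]2(C)[C@H](CC/C(C)=C/C(=O)O[Si](C)(C)C)C(C)=CC[C@@H]2[C@]1(C)C=O | intermediate
29 | (2E)-5-[(1R,4aS,5S,6S,8aS)-6-acetoxy-5-formyl-2,5,8a-trimethyl-1,4,4a,5,6,7,8,8a-octahydronaphthalen-1-yl]-3-methylpent-2-enoic acid | CC(=O)O[C@H]1CC[C@@]2(C)[C@H](CC/C(C)=C/C(=O)O)C(C)=CC[C@@H]2[C@]1(C)C=O | target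

Total step count: 17. Longest linear sequence: 13 steps (steps 5 to 9, then 10 to 17, counted from prop-2-yn-1-ol 9).

Steps most likely to fail

Step 15. The cycloaddition has to form two quaternary carbons (C4 and C10) and may therefore be slow. The (Z)-enal could then isomerise to the (E)-enal before it reacts, which would give the C4 epimer, or the syn (cis-fusing) transition state or the other diene face could compete. The fallback changes the dienophile to a thioester, whose geometry does not drift on heating. It sets out from 24: MnO2 and then NaClO2/NaH2PO4/2-methylbut-2-ene would give the (Z)-acid F1; EtSH, EDC and DMAP would give the S-ethyl (Z)-thioester F2; heating in toluene at 150 °C would give the cycloadduct thioester F3; diimide as in step 16 would give the dihydro thioester F4; Fukuyama reduction (Et3SiH, Pd/C, acetone) would then give the aldehyde, and the route is rejoined at 27.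

Step 9. Transmetalation and insertion of the hindered 1-methylalkenyl boronate may be slow, so that protodeboronation, 1,2-addition to the aldehyde or insufficient facial discrimination take over. The fallback replaces catalyst control by auxiliary control. It sets out from 3 and 15: cross-metathesis of 3 with 3-acryloyl-4-benzyl-1,3-oxazolidin-2-one (the enantiomer that delivers the C9 configuration of 18; second-generation Hoveyda–Grubbs catalyst) would give the N-enoyl oxazolidinone F5. The alkenylcopper reagent from 15 (t-BuLi; MgBr2·OEt2; CuBr·SMe2, THF, −78 °C) would add to the chelated s-cis imide anti to the benzyl group to give the conjugate adduct F6. LiBH4 would cleave the auxiliary to give the primary alcohol F7, and Dess–Martin oxidation would return to 18.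

Step 13. Deprotonation through the wrong rotamer would give the diene with C9 inside, which cannot cyclise, and C-acetylation or attack of the base on the aldehyde may also compete. The fallback replaces base-mediated dienolisation by a metal-catalysed elimination. It sets out from 21: Ac2O with catalytic Sc(OTf)3 would give the allylic geminal diacetate F8, and Pd(PPh3)4 with Et3N in THF at 65 °C would eliminate acetic acid through the acetoxy-substituted allylpalladium complex to give 23.

Further compounds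
F1 | step 15 | (Z)-acid: tert-butyl (2E,6R,7E,9E)-10-acetoxy-6-[(2Z,5Z)-6-carboxyhepta-2,5-dien-2-yl]-3,7-dimethyldeca-2,7,9-trienoate | CC(=O)O/C=C/C=C(C)/[C@H](CC/C(C)=C/C(=O)OC(C)(C)C)/C(C)=C\C/C=C(C)\C(=O)O
F2 | step 15 | S-ethyl (Z)-thioester of F1 | CC(=O)O/C=C/C=C(C)/[C@H](CC/C(C)=C/C(=O)OC(C)(C)C)/C(C)=C\C/C=C(C)\C(=O)SCC
F3 | step 15 | cycloadduct thioester (26 with C(=O)SEt in place of CHO) | CC(=O)O[C@H]1C=C[C@@]2(C)[C@H](CC/C(C)=C/C(=O)OC(C)(C)C)C(C)=CC[C@@H]2[C@]1(C)C(=O)SCC
F4 | step 15 | dihydro thioester (27 with C(=O)SEt in place of CHO) | CC(=O)O[C@H]1CC[C@@]2(C)[C@H](CC/C(C)=C/C(=O)OC(C)(C)C)C(C)=CC[C@@H]2[C@]1(C)C(=O)SCC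
F5 | step 9 | N-enoyl oxazolidinone (one enantiomer; the auxiliary is drawn without its configuration here and in F6): tert-butyl (2E,6E)-8-(4-benzyl-2-oxo-1,3-oxazolidin-3-yl)-3-methyl-8-oxoocta-2,6-dienoate | O=C(/C=C/CC/C(C)=C/C(=O)OC(C)(C)C)N1C(Cc2ccccc2)COC1=O
F6 | step 9 | conjugate adduct: tert-butyl (2E,6S)-8-(4-benzyl-2-oxo-1,3-oxazolidin-3-yl)-6-[(2Z,5Z)-7-{[tert-butyl(dimethyl)silyl]oxy}-6-methylhepta-2,5-dien-2-yl]-3-methyl-8-oxooct-2-enoate | O=C(C[C@H](CC/C(C)=C/C(=O)OC(C)(C)C)/C(C)=C\C/C=C(C)\CO[Si](C)(C)C(C)(C)C)N1C(Cc2ccccc2)COC1=O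
F7 | step 9 | primary alcohol: tert-butyl (2E,6S)-6-[(2Z,5Z)-7-{[tert-butyl(dimethyl)silyl]oxy}-6-methylhepta-2,5-dien-2-yl]-8-hydroxy-3-methyloct-2-enoate | OCC[C@H](CC/C(C)=C/C(=O)OC(C)(C)C)/C(C)=C\C/C=C(C)\CO[Si](C)(C)C(C)(C)C
F8 | step 13 | allylic geminal diacetate: tert-butyl (2E,6S,7RS,8E)-10,10-diacetoxy-6-[(2Z,5Z)-7-{[tert-butyl(dimethyl)silyl]oxy}-6-methylhepta-2,5-dien-2-yl]-3,7-dimethyldeca-2,8-dienoate | CC(=O)OC(OC(C)=O)/C=C/C(C)[C@H](CC/C(C)=C/C(=O)OC(C)(C)C)/C(C)=C\C/C=C(C)\CO[Si](C)(C)C(C)(C)C
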